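**Plan**
1. Retrosynthesis: ring C (eight-membered) is cut at C13=C15 (ring-closing metathesis), at C11–C12 and C14–C16 (two indium allylations) and at C8–C14 (vinyl addition to a C8 ketone), which leaves a trans-decalin.
2. The decalin is cut at once at C5–C10 and C2–C3: in ring A the C1 carbonyl lies between two enolisable carbons (C10, C2), and across the ring the quaternary C4 lies between an enone β-carbon (C5, activated by the C7 carbonyl of ring B) and an aldehyde carbon (C3). A Michael addition followed by an aldol addition therefore closes rings B and A from an open chain.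
3. The chain is built from (S)-5-(hydroxymethyl)furan-2(5H)-one (C7–C8–C9–C10–C1), 1,3-dioxolane (C11), (benzyloxymethyl)lithium (C2) and a vinyl iodide from 3-hydroxy-2,2-dimethylpropanal (C3–C6).
4. Forward order: lactone, open chain 14, rings B then A (step 11), ester pattern of rings A and B, C8 ketone, ring C last.
5. Stereochemistry: C9 comes from the chiral pool (anti radical addition, step 2); C10, C5, C2 and C3 are set in step 11, where the labile C8 and C10 centres converge; C1 by hydroxyl-directed reduction, C7 by LiBH(s-Bu)3, C8 by equatorial attack of a vinylcerium reagent; the ring alkene is Z by ring size.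

Key step: step 11

Remark: locants C1–C20 are the diterpenoid numbering used only in the text (ring A C1–C5/C10; ring B C5–C10; ring C C8–C14–C16–C15–C13–C12–C11–C9; C17 on C13, C18/C19 on C4, C20 on C10); syn/anti mean the same/opposite face as the C20 methyl group; 3-hydroxy-2,2-dimethylpropanal is taken as the monomer obtained by cracking the commercial dimer.

**Step 1**
Reactants: 1 (S)-5-(hydroxymethyl)furan-2(5H)-one
Product: 2 (S)-5-[(triethylsilyloxy)methyl]furan-2(5H)-one
Conditions: Et3SiCl, imidazole, CH2Cl2, 0 °C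
Reagents that add atoms: chlorotriethylsilane, CC[Si](Cl)(CC)CC
Why: Routine silylation of the primary alcohol; the triethylsilyl ether is chosen because step 7 can oxidise it directly to the aldehyde.

**Step 2**
Reactants: 2 (S)-5-[(triethylsilyloxy)methyl]furan-2(5H)-one
Product: 3 (4S,5S)-4-(1,3-dioxolan-2-yl)-5-[(triethylsilyloxy)methyl]dihydrofuran-2(3H)-one
Conditions: 1,3-dioxolane (solvent), Ph2CO (0.15 equiv), hν (350 nm), rt
Reagents that add atoms: 1,3-dioxolane, C1COCO1
Why: Benzophenone-sensitised hydrogen abstraction gives the 1,3-dioxolan-2-yl radical, which should add to the butenolide β-carbon anti to the C5 side chain (photochemical radical conjugate addition); this sets C9, the one chiral-pool-derived centre that is kept, and brings C11 as a masked aldehyde.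

**Step 3**
Reactants: 3 (4S,5S)-4-(1,3-dioxolan-2-yl)-5-[(triethylsilyloxy)methyl]dihydrofuran-2(3H)-one
Product: 4 (3S,4S,5S)-4-(1,3-dioxolan-2-yl)-3-methyl-5-[(triethylsilyloxy)methyl]dihydrofuran-2(3H)-one
Conditions: LiN(i-Pr)2, THF, −78 °C; MeI
Reagents that add atoms: iodomethane, CI
Why: α-Methylation of the lactone should occur anti to the neighbouring dioxolanyl group and brings in C20; the configuration of this centre does not matter because it is enolised in step 11.

**Step 4**
Reactants: 5 tributyl(iodomethyl)stannane; 6 benzyl alcohol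
Product: 7 tributyl[(benzyloxy)methyl]stannane
Conditions: NaH, THF, 0 °C to rt
Reagents that add atoms: none
Why: Williamson etherification of sodium benzyl oxide with the primary iodide gives the α-alkoxy stannane needed for tin–lithium exchange.

**Step 5**
Reactants: 4 (3S,4S,5S)-4-(1,3-dioxolan-2-yl)-3-methyl-5-[(triethylsilyloxy)methyl]dihydrofuran-2(3H)-one; 7 tributyl[(benzyloxy)methyl]stannane
Product: 8 (3S,4S,5S)-1-(benzyloxy)-4-(1,3-dioxolan-2-yl)-5-hydroxy-3-methyl-6-(triethylsilyloxy)hexan-2-one
Conditions: 7, n-BuLi, THF, −78 °C; then 4, −78 °C; aq. NH4Cl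
Reagents that add atoms: none
Why: Tin–lithium exchange gives (benzyloxymethyl)lithium, which should add once to the lactone carbonyl at −78 °C (the usual course for organolithium reagents and γ-lactones); this installs C2 with its oxygen, makes C1 a ketone and frees the C8 hydroxyl.

**Step 6**
Reactants: 8 (3S,4S,5S)-1-(benzyloxy)-4-(1,3-dioxolan-2-yl)-5-hydroxy-3-methyl-6-(triethylsilyloxy)hexan-2-one
Product: 9 (3S,4S,5S)-1-(benzyloxy)-5-(tert-butyldimethylsilyloxy)-4-(1,3-dioxolan-2-yl)-3-methyl-6-(triethylsilyloxy)hexan-2-one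
Conditions: t-BuMe2SiCl, imidazole, DMF, rt
Reagents that add atoms: tert-butyl(chloro)dimethylsilane, CC(C)(C)[Si](C)(C)Cl
Why: Silylation of the secondary alcohol fixes the γ-hydroxy ketone in its open-chain form and masks O8 for the base-mediated step 11.

**Step 7**
Reactants: 9 (3S,4S,5S)-1-(benzyloxy)-5-(tert-butyldimethylsilyloxy)-4-(1,3-dioxolan-2-yl)-3-methyl-6-(triethylsilyloxy)hexan-2-one
Product: 10 (2S,3S,4S)-6-(benzyloxy)-2-(tert-butyldimethylsilyloxy)-3-(1,3-dioxolan-2-yl)-4-methyl-5-oxohexanal
Conditions: (COCl)2, DMSO, CH2Cl2, −78 to −30 °C; Et3N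
Reagents that add atoms: none
Why: Swern conditions convert a primary triethylsilyl ether directly into the aldehyde (oxidative desilylation) while the secondary tert-butyldimethylsilyl ether is inert.

**Step 8**
Reactants: 11 3-hydroxy-2,2-dimethylpropanal
Product: 12 (E)-4-iodo-2,2-dimethylbut-3-en-1-ol
Conditions: CHI3, CrCl2, THF, 0 °C to rt
Reagents that add atoms: iodoform, IC(I)I
Why: Takai olefination of the non-enolisable aldehyde should give the E-vinyl iodide and tolerates the free hydroxyl.

**Step 9**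
Reactants: 10 (2S,3S,4S)-6-(benzyloxy)-2-(tert-butyldimethylsilyloxy)-3-(1,3-dioxolan-2-yl)-4-methyl-5-oxohexanal; 12 (E)-4-iodo-2,2-dimethylbut-3-en-1-ol
Product: 13 (3S,4S,5S,7E)-1-(benzyloxy)-5-(tert-butyldimethylsilyloxy)-4-(1,3-dioxolan-2-yl)-6,10-dihydroxy-3,9,9-trimethyldec-7-en-2-one (both C6 epimers)
Conditions: CrCl2, NiCl2 (cat.), DMSO/THF, rt
Reagents that add atoms: none
Why: Nozaki–Hiyama–Kishi coupling adds the alkenylchromium reagent to the aldehyde but not to the ketone and tolerates the free hydroxyl; the new carbinol centre is oxidised in the next step, so its configuration is irrelevant.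

**Step 10**
Reactants: 13 (3S,4S,5S,7E)-1-(benzyloxy)-5-(tert-butyldimethylsilyloxy)-4-(1,3-dioxolan-2-yl)-6,10-dihydroxy-3,9,9-trimethyldec-7-en-2-one
Product: 14 (3E,6S,7S,8S)-10-(benzyloxy)-6-(tert-butyldimethylsilyloxy)-7-(1,3-dioxolan-2-yl)-2,2,8-trimethyl-5,9-dioxodec-3-enal
Conditions: Dess–Martin periodinane, NaHCO3, CH2Cl2, rt
Reagents that add atoms: none
Why: One non-basic oxidant should turn the allylic alcohol into the E-enone (C7) and the neopentyl alcohol into the aldehyde (C3), giving the cyclisation substrate.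

**Step 11**
Reactants: 14 (3E,6S,7S,8S)-10-(benzyloxy)-6-(tert-butyldimethylsilyloxy)-7-(1,3-dioxolan-2-yl)-2,2,8-trimethyl-5,9-dioxodec-3-enal
Product: 17 decalin ketol, via C8-epimeric aldehyde 15 (not isolated), via Michael adduct 16 (not isolated)
Conditions: KOt-Bu (1.1 equiv), THF/t-BuOH (10:1), −40 to 0 °C; AcOH, −40 °C
Reagents that add atoms: none
Why: KOt-Bu enolises 14 reversibly, so C8 and C10 lose their configuration (14 equilibrates with 15 and with the C10 epimers) and all isomers drain through the tetrasubstituted C10 enolate; the closest known reaction type is the base-mediated domino intramolecular Michael–aldol reaction. Ring B closes first by a 6-(enolexo)-endo-trig Michael addition of C10 to C5 of the E-enone (giving 16), through a chair in which the C9 dioxolanyl and C8 silyloxy groups are equatorial. The fixed C9 centre controls C10 and C5: its hydrogen eclipses the enolate plane (allylic 1,3-strain), which puts C1 equatorial and the C10 methyl axial, and the E geometry of the enone puts C4 equatorial at C5, so the ring fusion should come out trans. After proton transfer, the potassium-chelated Z-enolate on the benzyloxy side of C1 closes ring A by a 6-(enolendo)-exo-trig aldol addition to the non-enolisable C3 aldehyde. In that cation-bridged chair the C2 benzyloxy group is equatorial (also the thermodynamic position, since C2 stays enolisable) and the C3 oxygen is axial, held with O1 and O2 on one potassium ion; C8 ends with the silyloxy group equatorial, away from the axial C10 methyl. The selectivity needed is C–C bond formation from the C10 enolate before the more acidic C2 site reacts, and the substrate secures it because the C2 enolate can only add reversibly to the C7 carbonyl or form eight- and ten-membered rings until ring B exists.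

**Step 12**
Reactants: 17 decalin ketol
Product: 18 decalin 1,3-diol
Conditions: catecholborane (4 equiv), THF, −10 °C; MeOH; aq. potassium sodium tartrate
Reagents that add atoms: none
Why: Hydroxyl-directed reduction of a β-hydroxy ketone with catecholborane: the C3–O–B chelate activates only the C1 carbonyl and external hydride delivery should give the syn-1,3-diol (1-OH axial, cis to 3-OH), while the C7 ketone, which has no free hydroxyl nearby, is left alone.

**Step 13**
Reactants: 18 decalin 1,3-diol
Product: 19 1,3-dibenzoate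
Conditions: BzCl, DMAP, pyridine, 60 °C
Reagents that add atoms: benzoyl chloride, O=C(Cl)c1ccccc1
Why: Nucleophilic catalysis by DMAP with excess acid chloride should acylate both hindered axial hydroxyls; no other free hydroxyl is present.

**Step 14**
Reactants: 19 1,3-dibenzoate
Product: 20 7-alcohol
Conditions: LiBH(s-Bu)3, THF, −78 °C; aq. NH4Cl
Reagents that add atoms: none
Why: The bulky borohydride should attack the C7 ketone from the equatorial direction (the usual course next to an equatorial α-substituent), giving the axial 7-OH cis to the C8 silyloxy group; the hindered benzoates should survive at −78 °C.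

**Step 15**
Reactants: 20 7-alcohol
Product: 21 2,7-diol
Conditions: H2 (1 atm), Pd(OH)2/C, EtOAc, rt
Reagents that add atoms: none
Why: Hydrogenolysis of the benzyl ether; the molecule holds no alkene at this stage and benzoates, silyl ether and acetal are inert.

**Step 16**
Reactants: 21 2,7-diol
Product: 22 2,7-diacetate
Conditions: Ac2O, DMAP (cat.), pyridine, 0 °C to rt
Reagents that add atoms: acetic anhydride, CC(=O)OC(C)=O
Why: Both remaining secondary hydroxyls (C2 equatorial, C7 axial) are acetylated in one operation, which completes the ester pattern of rings A and B.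

**Step 17**
Reactants: 22 2,7-diacetate
Product: 23 8-alcohol
Conditions: HF·pyridine, pyridine, THF, 0 °C to rt
Reagents that add atoms: none
Why: Fluoride cleaves the silyl ether under weakly acidic, buffered conditions, under which the cis-vicinal C7 acetate should not migrate and the esters and the acetal are stable.

**Step 18**
Reactants: 23 8-alcohol
Product: 24 8-ketone
Conditions: Dess–Martin periodinane, NaHCO3, CH2Cl2, rt
Reagents that add atoms: none
Why: Neutral oxidation removes the relay stereocentre at C8; the adjacent C9 centre already holds its equatorial, thermodynamically preferred configuration.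

**Step 19**
Reactants: 24 8-ketone
Product: 25 8-vinyl carbinol
Conditions: CH2=CHMgBr, CeCl3, THF, −78 °C
Reagents that add atoms: vinylmagnesium bromide, C=C[Mg]Br
Why: The weakly basic organocerium reagent adds to hindered, enolisable ketones faster than to esters; the axial trajectory is blocked by the 1,3-diaxial C20 methyl, so vinyl should enter equatorially and leave the tertiary hydroxyl axial and syn to C20 (the C8 configuration of the target), trans-diaxial to the C7 acetate so that no acyl shift can follow.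

**Step 20**
Reactants: 25 8-vinyl carbinol
Product: 26 α-hydroxy aldehyde
Conditions: O3, CH2Cl2, −78 °C; PPh3
Reagents that add atoms: ozone, [O-][O+]=O
Why: Ozonolysis of the only alkene with reductive work-up gives the C14 aldehyde on the quaternary carbinol carbon, which cannot epimerise.

**Step 21**
Reactants: 26 α-hydroxy aldehyde
Product: 27 homoallylic alcohol (both C14 epimers)
Conditions: In powder, allyl bromide, THF/H2O (1:1), rt
Reagents that add atoms: allyl bromide, C=CCBr
Why: Barbier-type indium allylation is tolerant of esters and is accelerated by the α-hydroxyl; the C14 carbinol configuration is irrelevant because it is oxidised in step 24.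

**Step 22**
Reactants: 27 homoallylic alcohol
Product: 29 bis-homoallylic triol (both C11 and C14 epimers), via hydroxy aldehyde 28 (not isolated)
Conditions: 1 M HCl, THF, 35 °C; then In powder, 3-bromo-2-methylprop-1-ene, rt
Reagents that add atoms: 3-bromo-2-methylprop-1-ene, CC(=C)CBr; water, O
Why: Acetal hydrolysis unmasks the C11 aldehyde (in equilibrium with its five-membered lactol), which is methallylated in the same aqueous medium by the indium reagent; indium allylation is known to work on lactols.

**Step 23**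
Reactants: 29 bis-homoallylic triol
Product: 30 cyclooctene triol
Conditions: second-generation Hoveyda–Grubbs catalyst (10 mol %), toluene (1 mM), 80 °C
Reagents that add atoms: none
Why: Ring-closing metathesis between the monosubstituted and the 1,1-disubstituted alkene, held gauche on the adjacent equatorial positions C8 and C9, should close the eight-membered ring; the trisubstituted alkene can only be Z in a ring of this size.

**Step 24**
Reactants: 30 cyclooctene triol
Product: 31 target CNP0214674.2
Conditions: Dess–Martin periodinane, NaHCO3, CH2Cl2, 0 °C to rt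
Reagents that add atoms: none
Why: Base-free oxidation of both secondary carbinols should give the 11,14-dione without moving the β,γ-alkene into conjugation or dehydrating the tertiary β-hydroxy ketone; all carbinol epimers converge on one compound.

**Compound list**
1 | (S)-5-(hydroxymethyl)furan-2(5H)-one | O=C1C=C[C@@H](CO)O1 | starting material
2 | (S)-5-[(triethylsilyloxy)methyl]furan-2(5H)-one | O=C1C=C[C@@H](CO[Si](CC)(CC)CC)O1 | intermediate
3 | (4S,5S)-4-(1,3-dioxolan-2-yl)-5-[(triethylsilyloxy)methyl]dihydrofuran-2(3H)-one (4,5-trans) | O=C1O[C@H](CO[Si](CC)(CC)CC)[C@@H](C2OCCO2)C1 | intermediate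
4 | (3S,4S,5S)-4-(1,3-dioxolan-2-yl)-3-methyl-5-[(triethylsilyloxy)methyl]dihydrofuran-2(3H)-one (3,4-trans, 4,5-trans) | O=C1O[C@H](CO[Si](CC)(CC)CC)[C@@H](C2OCCO2)[C@@H]1C | intermediate
5 | tributyl(iodomethyl)stannane | CCCC[Sn](CCCC)(CCCC)CI | starting material
6 | benzyl alcohol | OCc1ccccc1 | starting material
7 | tributyl[(benzyloxy)methyl]stannane | CCCC[Sn](CCCC)(CCCC)COCc1ccccc1 | intermediate
8 | (3S,4S,5S)-1-(benzyloxy)-4-(1,3-dioxolan-2-yl)-5-hydroxy-3-methyl-6-(triethylsilyloxy)hexan-2-one | CC[Si](CC)(CC)OC[C@@H](O)[C@@H](C1OCCO1)[C@H](C)C(=O)COCc1ccccc1 | intermediate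
9 | (3S,4S,5S)-1-(benzyloxy)-5-(tert-butyldimethylsilyloxy)-4-(1,3-dioxolan-2-yl)-3-methyl-6-(triethylsilyloxy)hexan-2-one | CC[Si](CC)(CC)OC[C@@H](O[Si](C)(C)C(C)(C)C)[C@@H](C1OCCO1)[C@H](C)C(=O)COCc1ccccc1 | intermediate
10 | (2S,3S,4S)-6-(benzyloxy)-2-(tert-butyldimethylsilyloxy)-3-(1,3-dioxolan-2-yl)-4-methyl-5-oxohexanal | O=C[C@@H](O[Si](C)(C)C(C)(C)C)[C@@H](C1OCCO1)[C@H](C)C(=O)COCc1ccccc1 | intermediate
11 | 3-hydroxy-2,2-dimethylpropanal | OCC(C)(C)C=O | starting material
12 | (E)-4-iodo-2,2-dimethylbut-3-en-1-ol | OCC(C)(C)/C=C/I | intermediate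
13 | (3S,4S,5S,7E)-1-(benzyloxy)-5-(tert-butyldimethylsilyloxy)-4-(1,3-dioxolan-2-yl)-6,10-dihydroxy-3,9,9-trimethyldec-7-en-2-one, both C6 epimers | OCC(C)(C)/C=C/C(O)[C@@H](O[Si](C)(C)C(C)(C)C)[C@@H](C1OCCO1)[C@H](C)C(=O)COCc1ccccc1 | intermediate
14 | (3E,6S,7S,8S)-10-(benzyloxy)-6-(tert-butyldimethylsilyloxy)-7-(1,3-dioxolan-2-yl)-2,2,8-trimethyl-5,9-dioxodec-3-enal | O=CC(C)(C)/C=C/C(=O)[C@@H](O[Si](C)(C)C(C)(C)C)[C@@H](C1OCCO1)[C@H](C)C(=O)COCc1ccccc1 | intermediate
15 | (3E,6R,7S,8S)-10-(benzyloxy)-6-(tert-butyldimethylsilyloxy)-7-(1,3-dioxolan-2-yl)-2,2,8-trimethyl-5,9-dioxodec-3-enal (C8 epimer of 14 in the text numbering) | O=CC(C)(C)/C=C/C(=O)[C@H](O[Si](C)(C)C(C)(C)C)[C@@H](C1OCCO1)[C@H](C)C(=O)COCc1ccccc1 | intermediate (not isolated)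
16 | Michael adduct: 4-[(benzyloxy)acetyl]-2-(tert-butyldimethylsilyloxy)-3-(1,3-dioxolan-2-yl)-4-methyl-5-(2-methyl-1-oxopropan-2-yl)cyclohexan-1-one; ring B with the C8, C9 and C5 substituents equatorial and the C10 methyl axial | O=CC(C)(C)[C@H]1CC(=O)[C@H](O[Si](C)(C)C(C)(C)C)[C@@H](C2OCCO2)[C@]1(C)C(=O)COCc1ccccc1 | intermediate (not isolated)
17 | decalin ketol: 2-(benzyloxy)-3-hydroxy-8-(tert-butyldimethylsilyloxy)-9-(1,3-dioxolan-2-yl)-4,4,10-trimethyl-trans-decalin-1,7-dione; 2-OBn equatorial, 3-OH axial, 8-OSi equatorial, these three and H-5, H-9 anti to C20 | c1ccccc1CO[C@H]1C(=O)[C@]2(C)[C@H](CC(=O)[C@H](O[Si](C)(C)C(C)(C)C)[C@H]2C2OCCO2)C(C)(C)[C@H]1O | intermediate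
18 | decalin 1,3-diol: 17 with C1 reduced to the axial 1-OH (anti to C20, cis to 3-OH); 7-ketone kept | c1ccccc1CO[C@H]1[C@@H](O)[C@]2(C)[C@H](CC(=O)[C@H](O[Si](C)(C)C(C)(C)C)[C@H]2C2OCCO2)C(C)(C)[C@H]1O | intermediate
19 | 1,3-dibenzoate of 18 | c1ccccc1CO[C@H]1[C@@H](OC(=O)c3ccccc3)[C@]2(C)[C@H](CC(=O)[C@H](O[Si](C)(C)C(C)(C)C)[C@H]2C2OCCO2)C(C)(C)[C@H]1OC(=O)c1ccccc1 | intermediate
20 | 7-alcohol: 19 with C7 reduced to the axial 7-OH (anti to C20, cis to 8-OSi) | c1ccccc1CO[C@H]1[C@@H](OC(=O)c3ccccc3)[C@]2(C)[C@H](C[C@H](O)[C@H](O[Si](C)(C)C(C)(C)C)[C@H]2C2OCCO2)C(C)(C)[C@H]1OC(=O)c1ccccc1 | intermediate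
21 | 2,7-diol: 20 without the benzyl group | O[C@H]1[C@@H](OC(=O)c3ccccc3)[C@]2(C)[C@H](C[C@H](O)[C@H](O[Si](C)(C)C(C)(C)C)[C@H]2C2OCCO2)C(C)(C)[C@H]1OC(=O)c1ccccc1 | intermediate
22 | 2,7-diacetate of 21 | CC(=O)O[C@H]1[C@@H](OC(=O)c3ccccc3)[C@]2(C)[C@H](C[C@H](OC(C)=O)[C@H](O[Si](C)(C)C(C)(C)C)[C@H]2C2OCCO2)C(C)(C)[C@H]1OC(=O)c1ccccc1 | intermediate
23 | 8-alcohol: 22 without the silyl group (8-OH equatorial, anti to C20) | CC(=O)O[C@H]1[C@@H](OC(=O)c3ccccc3)[C@]2(C)[C@H](C[C@H](OC(C)=O)[C@H](O)[C@H]2C2OCCO2)C(C)(C)[C@H]1OC(=O)c1ccccc1 | intermediate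
24 | 8-ketone: 2,7-diacetoxy-1,3-dibenzoyloxy-9-(1,3-dioxolan-2-yl)-4,4,10-trimethyl-trans-decalin-8-one | CC(=O)O[C@H]1[C@@H](OC(=O)c3ccccc3)[C@]2(C)[C@H](C[C@H](OC(C)=O)C(=O)[C@H]2C2OCCO2)C(C)(C)[C@H]1OC(=O)c1ccccc1 | intermediate
25 | 8-vinyl carbinol: 24 with vinyl added at C8; 8-OH axial and syn to C20, vinyl equatorial | CC(=O)O[C@H]1[C@@H](OC(=O)c3ccccc3)[C@]2(C)[C@H](C[C@H](OC(C)=O)[C@](O)(C=C)[C@H]2C2OCCO2)C(C)(C)[C@H]1OC(=O)c1ccccc1 | intermediate
26 | α-hydroxy aldehyde: 25 with the vinyl group cleaved to the C14 formyl group | CC(=O)O[C@H]1[C@@H](OC(=O)c3ccccc3)[C@]2(C)[C@H](C[C@H](OC(C)=O)[C@](O)(C=O)[C@H]2C2OCCO2)C(C)(C)[C@H]1OC(=O)c1ccccc1 | intermediate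
27 | homoallylic alcohol: C8 carries CH(OH)CH2CH=CH2 (both C14 epimers), C9 the dioxolanyl group | CC(=O)O[C@H]1[C@@H](OC(=O)c3ccccc3)[C@]2(C)[C@H](C[C@H](OC(C)=O)[C@](O)(C(O)CC=C)[C@H]2C2OCCO2)C(C)(C)[C@H]1OC(=O)c1ccccc1 | intermediate
28 | hydroxy aldehyde: 27 with the acetal hydrolysed to the C11 formyl group on C9 (in equilibrium with its lactol) | CC(=O)O[C@H]1[C@@H](OC(=O)c3ccccc3)[C@]2(C)[C@H](C[C@H](OC(C)=O)[C@](O)(C(O)CC=C)[C@H]2C=O)C(C)(C)[C@H]1OC(=O)c1ccccc1 | intermediate (not isolated)
29 | bis-homoallylic triol: C9 carries CH(OH)CH2C(CH3)=CH2, C8 carries OH and CH(OH)CH2CH=CH2 (both C11 and C14 epimers) | CC(=O)O[C@H]1[C@@H](OC(=O)c3ccccc3)[C@]2(C)[C@H](C[C@H](OC(C)=O)[C@](O)(C(O)CC=C)[C@H]2C(O)CC(C)=C)C(C)(C)[C@H]1OC(=O)c1ccccc1 | intermediate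
30 | cyclooctene triol: ring C closed, (Z)-C13=C15, hydroxyls at C8, C11 and C14 (C11/C14 epimers) | CC(=O)O[C@H]1[C@@H](OC(=O)c2ccccc2)[C@]2(C)[C@H](C[C@H](OC(C)=O)[C@]3(O)C(O)C/C=C(/C)CC(O)[C@H]32)C(C)(C)[C@H]1OC(=O)c1ccccc1 | intermediate
31 | CNP0214674.2: (1S,2R,3R,5R,7S,8S,9S,10R)-2,7-diacetoxy-1,3-dibenzoyloxy-8-hydroxy-11,14-dioxo 6/6/8 tricycle with (Z)-C13=C15 | CC(=O)O[C@H]1[C@@H](OC(=O)c2ccccc2)[C@]2(C)[C@H](C[C@H](OC(C)=O)[C@]3(O)C(=O)C/C=C(/C)CC(=O)[C@H]32)C(C)(C)[C@H]1OC(=O)c1ccccc1 | target

**Count and risks**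
Total step count: 24. Longest linear sequence: 22 steps (steps 1–3, 5–7 and 9–24, from 1).

The three steps most likely to fail:

Step 11. The congested Michael addition (a quaternary carbon formed next to a carbon that carries a quaternary neighbour) may be outrun by reversible addition of the C2 enolate to the C7 carbonyl, or the facial selectivity at C10/C5 may be poor. The fallback sets out from 10 and comes back at 17, and makes the acceptor carbon unhindered and linear. Aldehyde 11 is converted with dimethyl (1-diazo-2-oxopropyl)phosphonate and K2CO3 in MeOH into 2,2-dimethylbut-3-yn-1-ol F1. Addition of F1 to aldehyde 10 with Zn(OTf)2 and Et3N (selective for the aldehyde over the ketone) should give the propargylic diol F2, and Dess–Martin oxidation the ynone aldehyde F3. KOt-Bu should then bring about a 6-endo-dig Michael addition to the alkynone followed by the same aldol closure, giving the enone ketol F4. Hydrogenation of its C5=C6 bond over Pd/C poisoned with ethylenediamine (benzyl ether kept), from the face anti to C20 and to the axial C4 methyl, should set H-5 and return to 17.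

Step 23. Ring closure to the eight-membered ring may lose to oligomerisation, the 1,1-disubstituted alkene may fail to engage, or the four carbinol diastereomers may cyclise at very different rates. The fallback sets out from 29 and comes back at 31, and changes the order of events. Dess–Martin oxidation of 29 should give the single bis(β,γ-unsaturated) hydroxy diketone F6, in which C11 and C14 are trigonal. Ring-closing metathesis of F6 with the second-generation Hoveyda–Grubbs catalyst in dilute toluene, with 1,4-benzoquinone to suppress alkene migration, should then give 31 directly.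

Step 19. Enolisation of the α-acetoxy ketone, attack on the ester groups or poor facial selectivity may spoil the addition to the hindered C8 carbonyl. The fallback sets out from 24 and comes back at 25, and uses a smaller, linear and less basic nucleophile. HC≡CMgBr with CeCl3 in THF at −78 °C should give the tertiary propargylic alcohol F5 (ethynyl equatorial, hydroxyl axial). Partial hydrogenation of F5 over Pd/CaCO3 poisoned with Pb(OAc)2 and quinoline should give 25.

**Further compounds**
F1 | step 11 | 2,2-dimethylbut-3-yn-1-ol | OCC(C)(C)C#C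
F2 | step 11 | (3S,4S,5S)-1-(benzyloxy)-5-(tert-butyldimethylsilyloxy)-4-(1,3-dioxolan-2-yl)-6,10-dihydroxy-3,9,9-trimethyldec-7-yn-2-one, both C6 epimers | OCC(C)(C)C#CC(O)[C@@H](O[Si](C)(C)C(C)(C)C)[C@@H](C1OCCO1)[C@H](C)C(=O)COCc1ccccc1
F3 | step 11 | (6S,7S,8S)-10-(benzyloxy)-6-(tert-butyldimethylsilyloxy)-7-(1,3-dioxolan-2-yl)-2,2,8-trimethyl-5,9-dioxodec-3-ynal | O=CC(C)(C)C#CC(=O)[C@@H](O[Si](C)(C)C(C)(C)C)[C@@H](C1OCCO1)[C@H](C)C(=O)COCc1ccccc1
F4 | step 11 | enone ketol: 17 with a C5=C6 double bond (5-en-7-one), other centres as in 17 | c1ccccc1CO[C@H]1C(=O)[C@]2(C)C(=CC(=O)[C@H](O[Si](C)(C)C(C)(C)C)[C@H]2C2OCCO2)C(C)(C)[C@H]1O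
F5 | step 19 | 8-ethynyl carbinol: 24 with ethynyl added at C8, 8-OH axial and syn to C20 | CC(=O)O[C@H]1[C@@H](OC(=O)c3ccccc3)[C@]2(C)[C@H](C[C@H](OC(C)=O)[C@](O)(C#C)[C@H]2C2OCCO2)C(C)(C)[C@H]1OC(=O)c1ccccc1
F6 | step 23 | hydroxy diketone: 29 with C11 and C14 oxidised to ketones (but-3-enoyl on C8, 3-methylbut-3-enoyl on C9) | CC(=O)O[C@H]1[C@@H](OC(=O)c3ccccc3)[C@]2(C)[C@H](C[C@H](OC(C)=O)[C@](O)(C(=O)CC=C)[C@H]2C(=O)CC(C)=C)C(C)(C)[C@H]1OC(=O)c1ccccc1
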